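**Retrosynthetic overview**
1. Target ⇐ C11 acetylation and C7 dithioketal hydrolysis ⇐ C11 ketone ⇐ ethyl enol ether of the pentacyclic skeleton.
2. Cyclohexane and oxepane are formed together by an intramolecular Diels–Alder reaction of a bridged 3-(1-ethoxypropenyl)-2,5-dihydrofuran with a vinyl group carried on the C3 ether oxygen.
3. The diene comes from the enol triflate of an 11-oxabicyclo[6.2.1]undecan-9-one, made by Petasis–Ferrier contraction of a bridged 4-methylene-1,3-dioxolane.
4. Key bond C6–C7: the nine-membered ring is closed by intramolecular alkylation of a 2-lithio-1,3-dithiane (C7 acyl anion equivalent) with the C6 chloride on a cis-dioxolane template.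
5. Fragments: an α-alkoxy aldehyde (5-chloropentyne, Sharpless epoxidation, epoxide alcoholysis with a Roche-ester-derived alcohol) and a dithianyl hydroxy acid (glycidate + 1,3-dithiane). Ring order: dioxolane → oxonane → tetrahydrofuran → cyclohexane + oxepane.

Assumption: atoms are numbered as in eunicellanes (C2–O–C9 tetrahydrofuran, C3–O–C16 oxepane, C7 ketone, C11 acetate, C12 and C15 methyls); read from the SMILES the target is 1S,2S,3S,9S,10R,11R,12R,14S,15R.

**Route**

Step 1
Reactants: 1 methyl (S)-3-hydroxy-2-methylpropanoate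
Product: 2 methyl (S)-3-[(tert-butyldiphenylsilyl)oxy]-2-methylpropanoate
Conditions: TBDPSCl, imidazole, DMF, 0 °C → rt
Reagents that add atoms: tert-butyl(chloro)diphenylsilane CC(C)(C)[Si](Cl)(c1ccccc1)c1ccccc1
Why: Imidazole-promoted O-silylation masks the primary alcohol so the ester can be reduced and olefinated without β-elimination; the stereocentre is not touched.

Step 2
Reactants: 2 methyl (S)-3-[(tert-butyldiphenylsilyl)oxy]-2-methylpropanoate
Product: 3 (S)-3-[(tert-butyldiphenylsilyl)oxy]-2-methylpropanal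
Conditions: DIBAL-H (1.1 equiv), CH2Cl2, −78 °C; Rochelle salt
Reagents that add atoms: none
Why: Partial ester reduction with DIBAL-H stops at the aluminium hemiacetal at −78 °C and releases the aldehyde on work-up with the α-centre intact.

Step 3
Reactants: 3 (S)-3-[(tert-butyldiphenylsilyl)oxy]-2-methylpropanal
Product: 4 (R)-tert-butyl[(2-methylbut-3-en-1-yl)oxy]diphenylsilane
Conditions: Ph3PCH3Br, KHMDS, THF, 0 °C; then 3, −78 → 0 °C
Reagents that add atoms: methyltriphenylphosphonium bromide C[P+](c1ccccc1)(c1ccccc1)c1ccccc1.[Br-]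
Why: Wittig methylenation with the non-stabilised ylide is faster than α-epimerisation at low temperature, so the centre is kept (the descriptor changes to R only through priorities).

Step 4
Reactants: 4 (R)-tert-butyl[(2-methylbut-3-en-1-yl)oxy]diphenylsilane
Product: 5 (R)-2-methylbut-3-en-1-ol
Conditions: TBAF, THF, rt
Reagents that add atoms: none
Why: Fluoride desilylation frees the primary alcohol that later delivers C14–C17 with the C15 stereocentre already set.

Step 5
Reactants: 6 5-chloropent-1-yne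
Product: 8 (E)-6-chloro-3-methylhex-2-en-1-ol, via alkenylalane 7 (not isolated)
Conditions: Me3Al (2 equiv), Cp2ZrCl2 (20 mol%), CH2Cl2, rt; then n-BuLi, (CH2O)n, THF, −78 °C → rt
Reagents that add atoms: trimethylaluminium C[Al](C)C; formaldehyde (as paraformaldehyde) C=O
Why: Negishi zirconium-catalysed carboalumination adds Me and Al syn with methyl on the internal carbon, and hydroxymethylation of the alkenylalanate with retention gives the E trisubstituted allylic alcohol.

Step 6
Reactants: 8 (E)-6-chloro-3-methylhex-2-en-1-ol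
Product: 9 [(2R,3R)-3-(3-chloropropyl)-3-methyloxiran-2-yl]methanol
Conditions: Ti(OiPr)4 (10 mol%), D-(−)-DIPT (12 mol%), t-BuOOH, 4 Å MS, CH2Cl2, −20 °C
Reagents that add atoms: tert-butyl hydroperoxide CC(C)(C)OO
Why: Sharpless asymmetric epoxidation with the D-tartrate delivers oxygen to the face that gives the (2R,3R) epoxide (the geraniol case with the opposite tartrate), fixing the tertiary centre that becomes C3.

Step 7
Reactants: 9 [(2R,3R)-3-(3-chloropropyl)-3-methyloxiran-2-yl]methanol; 5 (R)-2-methylbut-3-en-1-ol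
Product: 10 (2R,3S)-6-chloro-3-methyl-3-{[(R)-2-methylbut-3-en-1-yl]oxy}hexane-1,2-diol
Conditions: 5 (2 equiv, excess recovered), BF3·OEt2 (10 mol%), CH2Cl2, −30 → 0 °C
Reagents that add atoms: none
Why: Lewis-acid epoxide alcoholysis occurs at the tertiary carbon with inversion (borderline SN2), which makes the tertiary ether O1 and sets C3 as S in one operation.

Step 8
Reactants: 10 (2R,3S)-6-chloro-3-methyl-3-{[(R)-2-methylbut-3-en-1-yl]oxy}hexane-1,2-diol
Product: 11 (S)-5-chloro-2-methyl-2-{[(R)-2-methylbut-3-en-1-yl]oxy}pentanal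
Conditions: NaIO4, THF/H2O (3:1), 0 °C
Reagents that add atoms: none
Why: Malaprade glycol cleavage gives the aldehyde (future C2), which has no α-hydrogen and so cannot epimerise at C3.

Step 9
Reactants: 12 methyl (S)-oxirane-2-carboxylate
Product: 13 lithium (S)-oxirane-2-carboxylate
Conditions: LiOH·H2O (1.0 equiv), THF/H2O, 0 °C; lyophilise
Reagents that add atoms: lithium hydroxide [Li+].[OH-]
Why: Cold saponification gives the glycidate salt, whose carboxylate is inert to the carbanion used next.

Step 10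
Reactants: 13 lithium (S)-oxirane-2-carboxylate; 14 1,3-dithiane
Product: 16 (S)-3-(1,3-dithian-2-yl)-2-hydroxypropanoic acid, via 2-lithio-1,3-dithiane 15 (not isolated)
Conditions: 14, n-BuLi, THF, −30 °C; then 13, DMPU, −30 → 0 °C; 1 M HCl to pH 2
Reagents that add atoms: none
Why: Corey–Seebach dithiane anion opens the epoxide at the terminal carbon (as organocuprates do with glycidate salts), so the C9 carbinol centre is retained and C7 arrives as a masked acyl anion.

Step 11
Reactants: 16 (S)-3-(1,3-dithian-2-yl)-2-hydroxypropanoic acid; 11 (S)-5-chloro-2-methyl-2-{[(R)-2-methylbut-3-en-1-yl]oxy}pentanal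
Product: 18 cis-(2S,5S)-2-[(S)-5-chloro-2-{[(R)-2-methylbut-3-en-1-yl]oxy}pentan-2-yl]-5-[(1,3-dithian-2-yl)methyl]-1,3-dioxolan-4-one, via bis-TMS hydroxy acid 17 (not isolated)
Conditions: 16, TMSCl, Et3N, CH2Cl2, rt; then 11, TMSOTf (10 mol%), CH2Cl2, −78 °C
Reagents that add atoms: none
Why: Silyl-mediated (Noyori-type) acetalisation of the hydroxy acid with the pivalaldehyde-like aldehyde gives the kinetic cis-2,5-dioxolanone, placing both chains on one face.

Step 12
Reactants: 18 cis-dioxolanone
Product: 19 (2S,4S)-2-[(S)-5-chloro-2-{[(R)-2-methylbut-3-en-1-yl]oxy}pentan-2-yl]-4-[(1,3-dithian-2-yl)methyl]-5-methylidene-1,3-dioxolane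
Conditions: Cp2TiMe2, toluene, 65 °C, dark
Reagents that add atoms: dimethyltitanocene C[Ti](C)(C1C=CC=C1)C1C=CC=C1
Why: Petasis methylenation converts the lactone carbonyl to the exocyclic enol ether (the new CH2 is C1) and removes the only electrophile that would interfere with organolithium chemistry.

Step 13
Reactants: 19 4-methylene-1,3-dioxolane
Product: 21 bridged enol acetal (7-methyl-10-methylidene-7-{[(R)-2-methylbut-3-en-1-yl]oxy}-9,11-dioxabicyclo[6.2.1]undecane-3-spiro-2'-(1,3-dithiane)), via lithiodithiane 20 (not isolated)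
Conditions: t-BuLi (1.05 equiv), THF–HMPA (9:1), −78 °C, 10 min; dilute to 2 mM with THF, −78 → 20 °C, 12 h
Reagents that add atoms: none
Why: Proposed new method: the 2-lithio-1,3-dithiane (C7 acyl anion equivalent) displaces the primary C6 chloride in an intramolecular Corey–Seebach alkylation, with the cis-dioxolane holding both chains on one face and the quaternary C3 adding a Thorpe–Ingold bias so that nine-membered ring closure can compete at high dilution; the closest known chemistry is Seebach's cyclisation of ω-chloroalkyl dithianes to three- to seven-membered rings and Takahashi's medium-ring closures with cyanohydrin anions; no new stereocentre is formed.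

Step 14
Reactants: 21 bridged enol acetal
Product: 22 bridged ketone (2-methyl-2-{[(R)-2-methylbut-3-en-1-yl]oxy}-11-oxabicyclo[6.2.1]undecan-9-one-6-spiro-2'-(1,3-dithiane))
Conditions: Me2AlCl (2.5 equiv), CH2Cl2, −78 → −20 °C
Reagents that add atoms: none
Why: Petasis–Ferrier rearrangement (dioxolane variant) ionises the acetal to an oxocarbenium/aluminium enolate pair that recloses C1–C2 to the tetrahydrofuran-3-one, and the nine-membered bridge allows only the 2,5-cis ring, which sets C2.

Step 15
Reactants: 22 bridged ketone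
Product: 24 bridged enol triflate (the undec-9-en-9-yl trifluoromethanesulfonate of 22), via potassium enolate 23 (not isolated)
Conditions: KHMDS, THF, −78 °C; then PhNTf2, −78 → 0 °C
Reagents that add atoms: N-phenylbis(trifluoromethanesulfonimide) O=S(=O)(N(c1ccccc1)S(=O)(=O)C(F)(F)F)C(F)(F)F
Why: Kinetic enolisation occurs at the CH2 (C1) and not at the bridgehead C9, and O-triflation gives the vinyl triflate, as in related bridged cladiellin ketones.

Step 16
Reactants: 25 ethoxyethyne
Product: 27 1-ethoxyprop-1-yne, via lithium ethoxyacetylide 26 (not isolated)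
Conditions: n-BuLi, THF, −78 °C; then MeI, −78 → 0 °C
Reagents that add atoms: iodomethane CI
Why: Acetylide alkylation installs the methyl that becomes the C12 methyl.

Step 17
Reactants: 27 1-ethoxyprop-1-yne
Product: 28 tributyl[(E)-1-ethoxyprop-1-en-1-yl]stannane (ethoxy and methyl cis)
Conditions: Bu3SnH, Pd(PPh3)4 (2 mol%), THF, 0 °C
Reagents that add atoms: tributyltin hydride CCCC[SnH](CCCC)CCCC
Why: Palladium-catalysed syn hydrostannation of an ynol ether places tin on the oxygen-bearing carbon, giving a stereodefined α-alkoxyvinylstannane (a propionyl anion equivalent).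

Step 18
Reactants: 24 bridged enol triflate; 28 tributyl[(E)-1-ethoxyprop-1-en-1-yl]stannane
Product: 29 bridged diene (9-[(Z)-1-ethoxyprop-1-en-1-yl]-2-methyl-2-{[(R)-2-methylbut-3-en-1-yl]oxy}-11-oxabicyclo[6.2.1]undec-9-ene-6-spiro-2'-(1,3-dithiane))
Conditions: 28 (1.5 equiv), Pd(PPh3)4 (10 mol%), LiCl (3 equiv), THF, 65 °C
Reagents that add atoms: none
Why: Stille coupling of a vinyl triflate with an α-alkoxyvinylstannane proceeds with retention, giving the 2-ethoxy diene with the methyl in the outside position.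

Step 19
Reactants: 29 bridged diene
Product: 30 pentacyclic ethyl enol ether (C10=C11, 11-OEt, 7,7-propylenedithio)
Conditions: toluene (5 mM), BHT, 180 °C, sealed tube
Reagents that add atoms: none
Why: Type-1 intramolecular Diels–Alder reaction in which the nine-membered bridge blocks the top face, so the tethered vinyl group can only add from below in the exo-tether mode, giving the trans-fused oxepane (C1 and C14), while the outside methyl ends cis to C2 (C12).

Step 20
Reactants: 30 pentacyclic ethyl enol ether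
Product: 31 pentacyclic C11 ketone (7,7-propylenedithio)
Conditions: 1 M HCl, THF, 0 °C
Reagents that add atoms: water O
Why: Enol ether hydrolysis protonates C10 from the face that carries H1, giving the cis-fused hydroisobenzofuran, and the cold dilute acid leaves the kinetically set C12 methyl alone.

Step 21
Reactants: 31 pentacyclic C11 ketone
Product: 32 pentacyclic (11R)-alcohol
Conditions: NaBH4, CeCl3·7H2O, MeOH, −40 °C
Reagents that add atoms: none
Why: Luche-type borohydride reduction attacks axially from the face opposite the axial C9 and C12-methyl groups and gives the equatorial 11R alcohol without base epimerisation.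

Step 22
Reactants: 32 pentacyclic (11R)-alcohol
Product: 33 C11 acetate (7,7-propylenedithio)
Conditions: Ac2O, pyridine, DMAP (cat.), CH2Cl2, rt
Reagents that add atoms: acetic anhydride CC(=O)OC(C)=O
Why: DMAP-catalysed acylation of the secondary alcohol; no stereocentre is affected.

Step 23
Reactants: 33 C11 acetate
Product: 34 CNP0288436.2
Conditions: PhI(O2CCF3)2, MeCN/H2O (9:1), 0 °C
Reagents that add atoms: water O
Why: Oxidative dethioacetalisation with a hypervalent iodine reagent releases the C7 ketone under conditions that spare the acetate and the β-alkoxy ketone; no alkene remains to interfere.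

**Compound list**
1 | methyl (S)-3-hydroxy-2-methylpropanoate | COC(=O)[C@@H](C)CO | starting material
2 | methyl (S)-3-[(tert-butyldiphenylsilyl)oxy]-2-methylpropanoate | COC(=O)[C@@H](C)CO[Si](c1ccccc1)(c1ccccc1)C(C)(C)C | intermediate
3 | (S)-3-[(tert-butyldiphenylsilyl)oxy]-2-methylpropanal | O=C[C@@H](C)CO[Si](c1ccccc1)(c1ccccc1)C(C)(C)C | intermediate
4 | (R)-tert-butyl[(2-methylbut-3-en-1-yl)oxy]diphenylsilane | C=C[C@@H](C)CO[Si](c1ccccc1)(c1ccccc1)C(C)(C)C | intermediate
5 | (R)-2-methylbut-3-en-1-ol | C=C[C@@H](C)CO | intermediate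
6 | 5-chloropent-1-yne | C#CCCCCl | starting material
7 | (E)-(5-chloro-2-methylpent-1-en-1-yl)dimethylalane | C[Al](C)/C=C(\C)CCCCl | intermediate
8 | (E)-6-chloro-3-methylhex-2-en-1-ol | OC/C=C(\C)CCCCl | intermediate
9 | [(2R,3R)-3-(3-chloropropyl)-3-methyloxiran-2-yl]methanol | OC[C@H]1O[C@]1(C)CCCCl | intermediate
10 | (2R,3S)-6-chloro-3-methyl-3-{[(R)-2-methylbut-3-en-1-yl]oxy}hexane-1,2-diol | OC[C@@H](O)[C@](C)(CCCCl)OC[C@H](C)C=C | intermediate
11 | (S)-5-chloro-2-methyl-2-{[(R)-2-methylbut-3-en-1-yl]oxy}pentanal | O=C[C@](C)(CCCCl)OC[C@H](C)C=C | intermediate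
12 | methyl (S)-oxirane-2-carboxylate | COC(=O)[C@@H]1CO1 | starting material
13 | lithium (S)-oxirane-2-carboxylate | [Li+].[O-]C(=O)[C@@H]1CO1 | intermediate
14 | 1,3-dithiane | C1CSCSC1 | starting material
15 | 2-lithio-1,3-dithiane | [Li]C1SCCCS1 | intermediate
16 | (S)-3-(1,3-dithian-2-yl)-2-hydroxypropanoic acid | OC(=O)[C@@H](O)CC1SCCCS1 | intermediate
17 | trimethylsilyl (S)-3-(1,3-dithian-2-yl)-2-[(trimethylsilyl)oxy]propanoate | C[Si](C)(C)OC(=O)[C@@H](O[Si](C)(C)C)CC1SCCCS1 | intermediate
18 | cis-(2S,5S)-2-[(S)-5-chloro-2-{[(R)-2-methylbut-3-en-1-yl]oxy}pentan-2-yl]-5-[(1,3-dithian-2-yl)methyl]-1,3-dioxolan-4-one | O=C1O[C@@H]([C@](C)(CCCCl)OC[C@H](C)C=C)O[C@H]1CC1SCCCS1 | intermediate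
19 | (2S,4S)-2-[(S)-5-chloro-2-{[(R)-2-methylbut-3-en-1-yl]oxy}pentan-2-yl]-4-[(1,3-dithian-2-yl)methyl]-5-methylidene-1,3-dioxolane | C=C1O[C@@H]([C@](C)(CCCCl)OC[C@H](C)C=C)O[C@H]1CC1SCCCS1 | intermediate
20 | 19 lithiated at the dithiane C2 (C7) | C=C1O[C@@H]([C@](C)(CCCCl)OC[C@H](C)C=C)O[C@H]1CC1([Li])SCCCS1 | intermediate
21 | bridged enol acetal: 7-methyl-10-methylidene-7-{[(R)-2-methylbut-3-en-1-yl]oxy}-9,11-dioxabicyclo[6.2.1]undecane-3-spiro-2'-(1,3-dithiane) | C=C1O[C@@H]2O[C@H]1CC1(SCCCS1)CCC[C@]2(C)OC[C@H](C)C=C | intermediate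
22 | bridged ketone: 2-methyl-2-{[(R)-2-methylbut-3-en-1-yl]oxy}-11-oxabicyclo[6.2.1]undecan-9-one-6-spiro-2'-(1,3-dithiane) | O=C1C[C@@H]2O[C@H]1CC1(SCCCS1)CCC[C@]2(C)OC[C@H](C)C=C | intermediate
23 | potassium enolate of 22 (C1=C10) | [K+].[O-]C1=C[C@@H]2O[C@H]1CC1(SCCCS1)CCC[C@]2(C)OC[C@H](C)C=C | intermediate
24 | bridged enol triflate (undec-9-en-9-yl trifluoromethanesulfonate of 22) | O=S(=O)(OC1=C[C@@H]2O[C@H]1CC1(SCCCS1)CCC[C@]2(C)OC[C@H](C)C=C)C(F)(F)F | intermediate
25 | ethoxyethyne | CCOC#C | starting material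
26 | lithium ethoxyacetylide | CCOC#C[Li] | intermediate
27 | 1-ethoxyprop-1-yne | CCOC#CC | intermediate
28 | tributyl[(E)-1-ethoxyprop-1-en-1-yl]stannane | CCO/C(=C\C)[Sn](CCCC)(CCCC)CCCC | intermediate
29 | bridged diene: 9-[(Z)-1-ethoxyprop-1-en-1-yl]-2-methyl-2-{[(R)-2-methylbut-3-en-1-yl]oxy}-11-oxabicyclo[6.2.1]undec-9-ene-6-spiro-2'-(1,3-dithiane) | CCO/C(=C\C)C1=C[C@@H]2O[C@H]1CC1(SCCCS1)CCC[C@]2(C)OC[C@H](C)C=C | intermediate
30 | pentacyclic ethyl enol ether (C10=C11, 11-OEt, 7,7-propylenedithio) | CCOC1=C2[C@@H]3[C@@H](C[C@H]1C)[C@@H](C)CO[C@@]1(C)CCCC4(SCCCS4)C[C@@H]2O[C@@H]31 | intermediate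
31 | pentacyclic C11 ketone (7,7-propylenedithio) | O=C1[C@@H]2[C@@H]3[C@@H](C[C@H]1C)[C@@H](C)CO[C@@]1(C)CCCC4(SCCCS4)C[C@@H]2O[C@@H]31 | intermediate
32 | pentacyclic (11R)-alcohol (7,7-propylenedithio) | O[C@H]1[C@@H]2[C@@H]3[C@@H](C[C@H]1C)[C@@H](C)CO[C@@]1(C)CCCC4(SCCCS4)C[C@@H]2O[C@@H]31 | intermediate
33 | C11 acetate (7,7-propylenedithio) | CC(=O)O[C@H]1[C@@H]2[C@@H]3[C@@H](C[C@H]1C)[C@@H](C)CO[C@@]1(C)CCCC4(SCCCS4)C[C@@H]2O[C@@H]31 | intermediate
34 | CNP0288436.2 | CC(=O)O[C@H]1[C@@H]2[C@@H]3[C@@H](C[C@H]1C)[C@@H](C)CO[C@@]1(C)CCCC(=O)C[C@@H]2O[C@@H]31 | target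

**Step count**
Total: 23 steps. Longest linear sequence: 17 steps (1–4, 7, 8, 11–15, 18–23).

**Steps most likely to fail**

Step 13 (nine-membered ring closure by dithiane alkylation). If oligomers or protonated 19 result, the C6–C7 bond is made between separate molecules and the ring is closed by reversible acetalisation instead. The fallback sets out from diol 10 and comes back at 21. Protection with 2,2-dimethoxypropane and PPTS gives the acetonide F1. 2-Lithio-1,3-dithiane 15 displaces its chloride in THF/HMPA to give the alkyl dithiane F2. A second lithiation (t-BuLi, HMPA) and opening of lithium glycidate 13 gives the acetonide hydroxy acid F3. Aqueous acetic acid gives the diol acid F4, and NaIO4 cleaves it to the aldehyde acid F5. Bis-silylation and TMSOTf at high dilution close the ring as the bridged dioxolanone F6, and Petasis methylenation of F6 gives 21.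

Step 19 (Diels–Alder reaction of an unactivated vinyl group, which may lose to a 1,5-hydrogen shift of the diene at 180 °C). The fallback activates the dienophile and removes the activating group afterwards; it sets out from triflate 24 and comes back at 30. Cross-metathesis with phenyl vinyl sulfone (Hoveyda–Grubbs II) gives the vinyl sulfone triflate F7. Stille coupling with 28 gives the sulfonyl diene F8. The cycloaddition then runs at 80–110 °C to the C13-sulfonyl cycloadduct F9 (configuration at C13 is of no consequence). Sodium amalgam (Na2HPO4, MeOH) removes the sulfone and gives 30.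

Step 20 (C10 protonation and survival of the axial C12 methyl). The fallback installs the methyl after the ring fusion has been secured under equilibrating conditions; it sets out from triflate 24 and comes back at 31. Stille coupling with commercial tributyl(1-ethoxyvinyl)stannane gives the 12-nor diene F10. The same Diels–Alder reaction gives the 12-nor enol ether F11. Hydrolysis followed by K2CO3/MeOH equilibration gives the cis-fused 12-nor ketone F12. α-Methylenation (paraformaldehyde, N-methylanilinium trifluoroacetate) gives the 12-methylidene ketone F13. L-Selectride 1,4-reduction with kinetic protonation of the enolate from the open face gives 31.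

**Further compounds**
F1 | step 13 | acetonide of diol 10 | CC1(C)OC[C@@H](O1)[C@](C)(CCCCl)OC[C@H](C)C=C
F2 | step 13 | alkyl dithiane (C6–C7 bond made) | CC1(C)OC[C@@H](O1)[C@](C)(CCCC1SCCCS1)OC[C@H](C)C=C
F3 | step 13 | acetonide hydroxy acid | CC1(C)OC[C@@H](O1)[C@](C)(CCCC1(SCCCS1)C[C@H](O)C(O)=O)OC[C@H](C)C=C
F4 | step 13 | diol acid | OC[C@@H](O)[C@](C)(CCCC1(SCCCS1)C[C@H](O)C(O)=O)OC[C@H](C)C=C
F5 | step 13 | aldehyde acid | O=C[C@](C)(CCCC1(SCCCS1)C[C@H](O)C(O)=O)OC[C@H](C)C=C
F6 | step 13 | bridged dioxolanone | O=C1O[C@@H]2O[C@H]1CC1(SCCCS1)CCC[C@]2(C)OC[C@H](C)C=C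
F7 | step 19 | vinyl sulfone triflate | O=S(=O)(OC1=C[C@@H]2O[C@H]1CC1(SCCCS1)CCC[C@]2(C)OC[C@H](C)/C=C/S(=O)(=O)c1ccccc1)C(F)(F)F
F8 | step 19 | sulfonyl diene | CCO/C(=C\C)C1=C[C@@H]2O[C@H]1CC1(SCCCS1)CCC[C@]2(C)OC[C@H](C)/C=C/S(=O)(=O)c1ccccc1
F9 | step 19 | C13-sulfonyl cycloadduct (C13 undefined) | CCOC1=C2[C@@H]3[C@@H](C([C@H]1C)S(=O)(=O)c1ccccc1)[C@@H](C)CO[C@@]1(C)CCCC4(SCCCS4)C[C@@H]2O[C@@H]31
F10 | step 20 | 12-nor diene | CCOC(=C)C1=C[C@@H]2O[C@H]1CC1(SCCCS1)CCC[C@]2(C)OC[C@H](C)C=C
F11 | step 20 | 12-nor enol ether | CCOC1=C2[C@@H]3[C@@H](CC1)[C@@H](C)CO[C@@]1(C)CCCC4(SCCCS4)C[C@@H]2O[C@@H]31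
F12 | step 20 | 12-nor C11 ketone | O=C1[C@@H]2[C@@H]3[C@@H](CC1)[C@@H](C)CO[C@@]1(C)CCCC4(SCCCS4)C[C@@H]2O[C@@H]31
F13 | step 20 | 12-methylidene C11 ketone | O=C1[C@@H]2[C@@H]3[C@@H](CC1=C)[C@@H](C)CO[C@@]1(C)CCCC4(SCCCS4)C[C@@H]2O[C@@H]31
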